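**Plan**

- Numbering follows the seco acid: C1 is the lactone carbonyl, C2 its α-CH2, C34 the OCH2. The single ring holds these 34 carbons and one oxygen (35 members).
- C2, the methylene next to the carbonyl C1, is the only acidifiable carbon of the 35-membered ring. The C2-C3 bond can therefore be made as an enoate C=C by phosphonate olefination and then saturated.
- Retrosynthetic cuts, in order: C2-C3 (ring opening to a C3 aldehyde and a C2 phosphonate), the acyl C1-O bond (phosphonoacetic acid plus a C32 chain), and C18-C19 (two C16 halves, both from hexadecane-1,16-diol).
- Forward: the two C16 halves are joined at C18-C19 by copper-catalysed Grignard coupling, the free hydroxyl is acylated (O-C1), the far terminus is unmasked and oxidised to the C3 aldehyde, the ring closes at C2-C3, and the alkene is hydrogenated.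
- Stereochemistry: the target has no stereocentre. The transient C2=C3 geometry (expected E) is erased by the final hydrogenation.

Key step: step 7

Remark: the target SMILES carries no stereodescriptor and is read as oxacyclopentatriacontan-2-one, C34H66O2 (one C=O, 33 CH2, one ring oxygen).

**Route**

Step 1
Reactants: 1 hexadecane-1,16-diol
Product: 2 16-bromohexadecan-1-ol
Conditions: 48% aq HBr (1.1 equiv), toluene, reflux
Reagents that add atoms: hydrogen bromide, Br
Why: Nucleophilic substitution (SN2) of a protonated primary hydroxyl by bromide under two-phase HBr/toluene conditions is a standard monobromination of symmetrical α,ω-diols, because the bromo alcohol passes into toluene as hydrogen-bonded aggregates that keep its remaining hydroxyl away from the aqueous acid.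

Step 2
Reactants: 2 16-bromohexadecan-1-ol
Product: 3 [(16-bromohexadecyl)oxy](tert-butyl)dimethylsilane
Conditions: TBSCl, imidazole, CH2Cl2/DMF, 0 °C to rt
Reagents that add atoms: tert-butyldimethylsilyl chloride (TBSCl), CC(C)(C)[Si](C)(C)Cl
Why: Imidazole-promoted silylation of the primary alcohol is fast at room temperature and should leave the primary bromide untouched, and the silyl ether is inert to magnesium and to the Grignard reagent needed next.

Step 3
Reactants: 3 [(16-bromohexadecyl)oxy](tert-butyl)dimethylsilane; 2 16-bromohexadecan-1-ol
Product: 6 32-[(tert-butyldimethylsilyl)oxy]dotriacontan-1-ol, via silyloxyhexadecylmagnesium bromide 4 (not isolated), via chloromagnesium bromohexadecanolate 5 (not isolated)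
Conditions: (a) 3, Mg, cat. BrCH2CH2Br, THF, 45 °C; (b) 2, MeMgCl (1.0 equiv), THF, −20 °C; (c) (a) added to (b), Li2CuCl4 (3 mol %), THF/NMP, −20 °C to rt; aq NH4Cl
Reagents that add atoms: none
Why: Kochi-type copper-catalysed alkyl-alkyl coupling, in which the Grignard reagent reduces Li2CuCl4 to a monovalent copper species whose alkylcuprate displaces the primary bromide of 5 (SN2) to form C18-C19, while the hydroxyl of 2, stored beforehand as its magnesium alkoxide, neither quenches the nucleophile nor reacts with it, so the C32 chain should emerge with its two oxygens already differentiated.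

Step 4
Reactants: 6 32-[(tert-butyldimethylsilyl)oxy]dotriacontan-1-ol; 7 diethylphosphonoacetic acid
Product: 8 32-[(tert-butyldimethylsilyl)oxy]dotriacontyl 2-(diethoxyphosphoryl)acetate
Conditions: DCC, DMAP (cat.), CH2Cl2, 0 °C to rt (gentle warming to dissolve 6)
Reagents that add atoms: none
Why: Steglich esterification, in which DCC activates the acid as an O-acylisourea and DMAP relays it as an acylpyridinium ion to the unhindered primary alcohol under neutral conditions that leave the silyl ether and the phosphonate esters intact.

Step 5
Reactants: 8 32-[(tert-butyldimethylsilyl)oxy]dotriacontyl 2-(diethoxyphosphoryl)acetate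
Product: 9 32-hydroxydotriacontyl 2-(diethoxyphosphoryl)acetate
Conditions: HF·pyridine, pyridine, THF, 0 °C to rt
Reagents that add atoms: none
Why: Fluoride-driven desilylation with pyridine-buffered HF cleaves the primary TBS ether through formation of the strong Si-F bond, and this mildly acidic, non-nucleophilic medium should not affect the carboxylic ester or the phosphonate ethyl esters.

Step 6
Reactants: 9 32-hydroxydotriacontyl 2-(diethoxyphosphoryl)acetate
Product: 10 32-oxodotriacontyl 2-(diethoxyphosphoryl)acetate
Conditions: Dess–Martin periodinane, NaHCO3, CH2Cl2, rt; crude aldehyde used at once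
Reagents that add atoms: none
Why: Dess–Martin oxidation proceeds by alkoxide exchange at hypervalent iodine, stops at the aldehyde, and under bicarbonate buffering should be too mild to enolise the aldehyde or to attack the acidic phosphonoacetate methylene.

Step 7
Reactants: 10 32-oxodotriacontyl 2-(diethoxyphosphoryl)acetate
Product: 11 (E)-oxacyclopentatriacont-3-en-2-one
Conditions: LiCl (excess), DBU, MeCN/THF (1:1), 40 °C, 10 in THF added by syringe pump over 16 h, final concentration ≤ 1 mM
Reagents that add atoms: none
Why: LiCl binds the phosphoryl and ester carbonyl oxygens of the phosphonoacetate, so that DBU deprotonates C2 reversibly and only a small standing amount of the lithium phosphonoenolate exists; this carbanion adds to the aldehyde carbon C3, the adduct closes to an oxaphosphetane and loses lithium diethyl phosphate irreversibly to leave the C2=C3 enoate. The closest known reaction type is the intramolecular Horner–Wadsworth–Emmons macrocyclisation of ω-formyl phosphonoacetates under Masamune–Roush conditions (lithium salt plus amine base), a standard closure for large-ring lactones. The single 35-membered ring closes end to end; in the carbon-carbon bond-forming addition this is a 35-exo-trig attack of C2 on the C3 carbonyl, whose oxygen stays outside the ring. No stereocentre arises; the alkene should be mainly E, as usual for stabilised phosphonates in a strain-free ring, and either geometry is acceptable because step 8 removes it. The selectivity required is ring closure over chain-to-chain olefination: the substrate secures it by having exactly one acidifiable CH2 and one unhindered, unbranched aldehyde on a flexible strain-free tether, so that the only productive pairing at low concentration is head to tail within one molecule, and the slow addition in a THF-containing medium keeps the waxy chain dissolved and its standing concentration far below the effective molarity of large-ring closure.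

Step 8
Reactants: 11 (E)-oxacyclopentatriacont-3-en-2-one
Product: 12 oxacyclopentatriacontan-2-one
Conditions: H2 (1 atm), 10% Pd/C, EtOAc/THF, rt
Reagents that add atoms: none
Why: Heterogeneous catalytic hydrogenation should add H2 across the conjugated disubstituted C2=C3 bond of either geometric isomer, and the lactone, having no benzylic or allylic C-O bond, is stable to Pd/C under one atmosphere of hydrogen.

**Compound list**

1 | hexadecane-1,16-diol | OCCCCCCCCCCCCCCCCO | starting material
2 | 16-bromohexadecan-1-ol | OCCCCCCCCCCCCCCCCBr | intermediate
3 | [(16-bromohexadecyl)oxy](tert-butyl)dimethylsilane | CC(C)(C)[Si](C)(C)OCCCCCCCCCCCCCCCCBr | intermediate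
4 | {16-[(tert-butyldimethylsilyl)oxy]hexadecyl}magnesium bromide | CC(C)(C)[Si](C)(C)OCCCCCCCCCCCCCCCC[Mg]Br | intermediate
5 | chloromagnesium 16-bromohexadecan-1-olate | BrCCCCCCCCCCCCCCCCO[Mg]Cl | intermediate
6 | 32-[(tert-butyldimethylsilyl)oxy]dotriacontan-1-ol | CC(C)(C)[Si](C)(C)OCCCCCCCCCCCCCCCCCCCCCCCCCCCCCCCCO | intermediate
7 | diethylphosphonoacetic acid | CCOP(=O)(OCC)CC(=O)O | starting material
8 | 32-[(tert-butyldimethylsilyl)oxy]dotriacontyl 2-(diethoxyphosphoryl)acetate | CCOP(=O)(OCC)CC(=O)OCCCCCCCCCCCCCCCCCCCCCCCCCCCCCCCCO[Si](C)(C)C(C)(C)C | intermediate
9 | 32-hydroxydotriacontyl 2-(diethoxyphosphoryl)acetate | CCOP(=O)(OCC)CC(=O)OCCCCCCCCCCCCCCCCCCCCCCCCCCCCCCCCO | intermediate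
10 | 32-oxodotriacontyl 2-(diethoxyphosphoryl)acetate | CCOP(=O)(OCC)CC(=O)OCCCCCCCCCCCCCCCCCCCCCCCCCCCCCCCC=O | intermediate
11 | (E)-oxacyclopentatriacont-3-en-2-one | O=C1/C=C/CCCCCCCCCCCCCCCCCCCCCCCCCCCCCCCO1 | intermediate
12 | oxacyclopentatriacontan-2-one | O=C1CCCCCCCCCCCCCCCCCCCCCCCCCCCCCCCCCO1 | target

**Count**

Total steps: 8. Longest linear sequence: 8 steps (1 to 12).

**Steps most likely to fail**

1. Step 7 (macrocyclisation). Bimolecular olefination between two chains may compete with the entropically costly end-to-end closure. Aggregation or precipitation of the polymethylene chain in the polar medium would raise the local concentration, so dimeric and oligomeric enoates would form in place of the monomeric ring. The fallback sets out from 6 and returns at 11; it makes the C2=C3 alkene intermolecularly and closes the ring at the ester bond. Dess–Martin oxidation of 6 gives 32-[(tert-butyldimethylsilyl)oxy]dotriacontanal F1. A Horner–Wadsworth–Emmons reaction with triethyl phosphonoacetate (LiCl, DBU, THF/MeCN) gives ethyl (E)-34-[(tert-butyldimethylsilyl)oxy]tetratriacont-2-enoate F2. HF·pyridine removes the silyl group to give ethyl (E)-34-hydroxytetratriacont-2-enoate F3. LiOH in THF/MeOH/H2O followed by aq HCl gives (E)-34-hydroxytetratriacont-2-enoic acid F4. Yamaguchi macrolactonisation (2,4,6-trichlorobenzoyl chloride, Et3N, THF, then slow addition to DMAP in toluene at 80 °C) should give 11, which enters step 8.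

2. Step 3 (chain coupling). The chloromagnesium alkoxide 5 may aggregate or precipitate, and incompletely deprotonated 2 may protonate Grignard reagent 4, so the cross-coupling would stall and reduced or homocoupled C16 material would dominate. The fallback sets out from 3 and returns at 6; the electrophile carries an ester in place of the hydroxyl. Commercial 16-bromohexadecanoic acid is esterified (MeOH, cat. H2SO4) to methyl 16-bromohexadecanoate F5. F5 is coupled with Grignard reagent 4 prepared from 3 (Li2CuCl4, THF/NMP, −20 °C, where the ester is tolerated) to give methyl 32-[(tert-butyldimethylsilyl)oxy]dotriacontanoate F6. LiAlH4 in THF at 0 °C reduces F6 to 6.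

3. Step 4 (acylation). The carbodiimide-activated, C-H acidic phosphonoacetic acid may drain into N-acylurea and self-condensation products while the waxy, sparingly soluble alcohol 6 reacts slowly, leaving the acylation incomplete. The fallback sets out from 6 and returns at 8; the phosphorus-carbon bond is made after the ester. Bromoacetyl bromide and pyridine in CH2Cl2 at 0 °C convert 6 into 32-[(tert-butyldimethylsilyl)oxy]dotriacontyl 2-bromoacetate F7. A Michaelis–Arbuzov reaction of F7 with neat triethyl phosphite at 120 °C gives 8.

**Further compounds**

F1 | step 7 | 32-[(tert-butyldimethylsilyl)oxy]dotriacontanal | CC(C)(C)[Si](C)(C)OCCCCCCCCCCCCCCCCCCCCCCCCCCCCCCCC=O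
F2 | step 7 | ethyl (E)-34-[(tert-butyldimethylsilyl)oxy]tetratriacont-2-enoate | CCOC(=O)/C=C/CCCCCCCCCCCCCCCCCCCCCCCCCCCCCCCO[Si](C)(C)C(C)(C)C
F3 | step 7 | ethyl (E)-34-hydroxytetratriacont-2-enoate | CCOC(=O)/C=C/CCCCCCCCCCCCCCCCCCCCCCCCCCCCCCCO
F4 | step 7 | (E)-34-hydroxytetratriacont-2-enoic acid | OC(=O)/C=C/CCCCCCCCCCCCCCCCCCCCCCCCCCCCCCCO
F5 | step 3 | methyl 16-bromohexadecanoate | COC(=O)CCCCCCCCCCCCCCCBr
F6 | step 3 | methyl 32-[(tert-butyldimethylsilyl)oxy]dotriacontanoate | COC(=O)CCCCCCCCCCCCCCCCCCCCCCCCCCCCCCCO[Si](C)(C)C(C)(C)C
F7 | step 4 | 32-[(tert-butyldimethylsilyl)oxy]dotriacontyl 2-bromoacetate | BrCC(=O)OCCCCCCCCCCCCCCCCCCCCCCCCCCCCCCCCO[Si](C)(C)C(C)(C)C
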